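**Plan**

- Retrosynthesis: the acylcyclohexanetrione ring (C1 = ring C=O, C2 = propanoyl-bearing carbon, C3 and C5 = enol carbons, C4 = CMe2, C6 = bridge-bearing carbon) is cut at C5–C6 and C1–C2, two enolate-to-acyl (Claisen) bonds. This gives aryl lactone 10 (bridge CH2, C6, C1) and enol lactone 14 (C2–C5 with the gem-dimethyl and propanoyl groups), two fragments of similar size.
- Enabling feature: the hydroxyl at C5 of the chromene is ortho to the C6 methylene bridge, so its oxygen, the bridge carbon and ring carbons C6 and C1 can be stored as a temporary six-membered aryl lactone. Every carbon of the carbocycle is a carbonyl carbon or lies between two of them.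
- Forward order: pyran ring of the chromene (1 + 2 → 4), temporary lactone ring (4 + 5 + 6 → 10), enol lactone 14 from 11 and 12, then the carbocycle last by union of 10 and 14. Both lactone rings open and no atom is lost (C17H18O5 + C9H12O3 = C26H30O8).
- Stereochemistry: the target has no stereocentre and no stereogenic double bond. The sp3 centres of 9 and 15 are racemic and vanish by decarboxylation or enolisation.

Key step: step 5

Assumption: 16 is written in the dienol tautomer of the given structure; 13 and 15 are written as keto forms although they should be largely enolised; 6 stands for the monomer delivered by paraformaldehyde.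

**Step 1**
Reactants: 1 1-(2,4,6-trihydroxyphenyl)propan-1-one (flopropione); 2 3-methylbut-2-enal
Product: 4 1-(5,7-dihydroxy-2,2-dimethyl-2H-chromen-8-yl)propan-1-one, via oxatriene 3 (not isolated)
Conditions: 2 (1.1 equiv), ethylenediammonium diacetate (10 mol%), toluene–THF, 80 °C
Reagents that add atoms: none
Why: Amine-salt-catalysed Knoevenagel-type condensation of the enal with a free ring carbon of the phloroglucinol should give oxatriene 3, and its oxa-6π electrocyclisation through the carbonyl oxygen ortho to the propanoyl group closes the 2,2-dimethyl-2H-pyran ring (formal [3+3] chromene annulation); no stereocentre is formed, and the 6-acyl regioisomer from closure through the para oxygen would be removed by chromatography.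

**Step 2**
Reactants: 4 1-(5,7-dihydroxy-2,2-dimethyl-2H-chromen-8-yl)propan-1-one; 5 2,2-dimethyl-1,3-dioxane-4,6-dione (Meldrum's acid); 6 formaldehyde (used as paraformaldehyde)
Product: 10 5-hydroxy-8,8-dimethyl-6-propanoyl-3,4-dihydro-2H,8H-pyrano[2,3-f]chromen-2-one, via methylidene Meldrum's acid 7 (not isolated), via Meldrum's acid Michael adduct 8 (not isolated), via lactone acid 9 (not isolated)
Conditions: 5 (1.2 equiv), paraformaldehyde (1.1 equiv), pyridine, 100 °C
Reagents that add atoms: none
Why: Yonemitsu-type three-component condensation, the known phenol–aldehyde–Meldrum's acid route to 3,4-dihydrocoumarins: Knoevenagel condensation of 5 with 6 gives the strong acceptor 7, the only free ring carbon of 4 (C6, between two hydroxyls) adds to it to give 8, the unchelated C5 hydroxyl opens the dioxanedione with loss of acetone, and the malonic-type acid 9 loses CO2 in hot pyridine, which also removes its racemic C3 centre.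

**Step 3**
Reactants: 11 methyl 2,2-dimethyl-3-oxobutanoate; 12 N-methoxy-N-methylpropanamide
Product: 13 methyl 2,2-dimethyl-3,5-dioxoheptanoate
Conditions: LiN(i-Pr)2 (1.1 equiv), THF, −78 °C; then 12, −78 to 0 °C; then 1 M HCl
Reagents that add atoms: none
Why: The kinetic lithium enolate of the methyl ketone (the only enolisable position of 11) is acylated by the Weinreb amide, whose chelated tetrahedral adduct releases the 1,3-diketone only on work-up, so neither over-addition nor quenching of the enolate by the product should occur (Weinreb ketone synthesis with a ketone enolate, a crossed Claisen-type acylation).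

**Step 4**
Reactants: 13 methyl 2,2-dimethyl-3,5-dioxoheptanoate
Product: 14 6-ethyl-3,3-dimethyl-2H-pyran-2,4(3H)-dione
Conditions: p-TsOH·H2O (10 mol%), toluene, reflux, 4 Å molecular sieves in a Soxhlet (removal of MeOH)
Reagents that add atoms: none
Why: Acid-catalysed enol-lactonisation (intramolecular transesterification by the C5 enol), helped by the gem-dimethyl effect and driven by removal of methanol, is the cyclisation that turns 3,5-dioxoalkanoates into pyranones, and the absence of base avoids the competing carbon Dieckmann closure through the terminal CH2.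

**Step 5**
Reactants: 10 5-hydroxy-8,8-dimethyl-6-propanoyl-3,4-dihydro-2H,8H-pyrano[2,3-f]chromen-2-one; 14 6-ethyl-3,3-dimethyl-2H-pyran-2,4(3H)-dione
Product: 16 6-[(5,7-dihydroxy-2,2-dimethyl-8-propanoyl-2H-chromen-6-yl)methyl]-3,5-dihydroxy-4,4-dimethyl-2-propanoylcyclohexa-2,5-dien-1-one, via acyl lactone 15 (not isolated)
Conditions: LiN(SiMe3)2 (3.1 equiv), THF, −78 °C; then 14 (1.2 equiv), −78 to −20 °C; then AcOH (1.0 equiv), −20 °C to rt; 1 M HCl work-up
Reagents that add atoms: none
Why: Proposed new method: an anionic [4+2] annulation by two consecutive acyl transfers, in which the lithium enolate at C3 of aryl lactone 10 attacks the enol-lactone carbonyl C2 of 14, the pyrandione ring opens to the 3,5-diketonate of 15, and, once acetic acid has returned the proton that the third equivalent of base took from C3 of 15, the central diketonate carbon attacks the aryl lactone carbonyl and expels the C5 phenoxide. The closest known reaction types are the crossed Claisen acylation of ester and lactone enolates by enol esters and the Baker–Venkataraman/Dieckmann oxygen-to-carbon acyl transfer onto a 1,3-dicarbonyl carbon, merged here in the manner of Michael–Claisen (Staunton–Weinreb-type) annulations. The carbocycle closes in a 6-exo-trig Dieckmann mode through a six-membered transition state, and the leaving group is the temporary lactone ring itself, so the union is an isomerising addition 10 + 14 = 16. No lasting stereocentre is formed, since C3 of 15 becomes the sp2 ring carbon C6 that carries the bridge. The step needs enolisation of the lactone and not of the aryl ethyl ketone, which the chelated ortho-oxido aryl ketone (a vinylogous carboxylate, far less acidic) should secure, and attack at C2 of 14 and not at its ketone C4 or conjugate position C6, which the hard lithium enolate at low temperature and the reversibility of ketone addition against the irreversible ring opening should favour. Carbon- over oxygen-acylation in the closure is secured thermodynamically, because an enol lactone formed by oxygen attack remains an acyl donor and only the carbon-acylated trione leaves the equilibria as its stabilised dianion.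

**Compound list**

1 | 1-(2,4,6-trihydroxyphenyl)propan-1-one (flopropione) | CCC(=O)c1c(O)cc(O)cc1O | starting material
2 | 3-methylbut-2-enal | CC(C)=CC=O | starting material
3 | (6Z)-3,5-dihydroxy-6-(3-methylbut-2-en-1-ylidene)-2-propanoylcyclohexa-2,4-dien-1-one (oxatriene) | CCC(=O)C1=C(O)C=C(O)/C(=C/C=C(C)C)C1=O | intermediate
4 | 1-(5,7-dihydroxy-2,2-dimethyl-2H-chromen-8-yl)propan-1-one | CCC(=O)c1c(O)cc(O)c2C=CC(C)(C)Oc12 | intermediate
5 | 2,2-dimethyl-1,3-dioxane-4,6-dione (Meldrum's acid) | CC1(C)OC(=O)CC(=O)O1 | starting material
6 | formaldehyde (used as paraformaldehyde) | C=O | starting material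
7 | 2,2-dimethyl-5-methylidene-1,3-dioxane-4,6-dione | C=C1C(=O)OC(C)(C)OC1=O | intermediate
8 | 5-[(5,7-dihydroxy-2,2-dimethyl-8-propanoyl-2H-chromen-6-yl)methyl]-2,2-dimethyl-1,3-dioxane-4,6-dione | CCC(=O)c1c(O)c(CC2C(=O)OC(C)(C)OC2=O)c(O)c2C=CC(C)(C)Oc12 | intermediate
9 | 5-hydroxy-8,8-dimethyl-2-oxo-6-propanoyl-3,4-dihydro-2H,8H-pyrano[2,3-f]chromene-3-carboxylic acid (racemic) | CCC(=O)c1c(O)c2CC(C(=O)O)C(=O)Oc2c2C=CC(C)(C)Oc12 | intermediate
10 | 5-hydroxy-8,8-dimethyl-6-propanoyl-3,4-dihydro-2H,8H-pyrano[2,3-f]chromen-2-one (lactone closed on the C5 oxygen of 4, CH2CH2 on C6) | CCC(=O)c1c(O)c2CCC(=O)Oc2c2C=CC(C)(C)Oc12 | intermediate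
11 | methyl 2,2-dimethyl-3-oxobutanoate | CC(=O)C(C)(C)C(=O)OC | starting material
12 | N-methoxy-N-methylpropanamide | CCC(=O)N(C)OC | starting material
13 | methyl 2,2-dimethyl-3,5-dioxoheptanoate | CCC(=O)CC(=O)C(C)(C)C(=O)OC | intermediate
14 | 6-ethyl-3,3-dimethyl-2H-pyran-2,4(3H)-dione | CCC1=CC(=O)C(C)(C)C(=O)O1 | intermediate
15 | 3-(2,2-dimethyl-3,5-dioxoheptanoyl)-5-hydroxy-8,8-dimethyl-6-propanoyl-3,4-dihydro-2H,8H-pyrano[2,3-f]chromen-2-one (racemic, present as lithium salts) | CCC(=O)CC(=O)C(C)(C)C(=O)C1Cc2c(O)c(C(=O)CC)c3OC(C)(C)C=Cc3c2OC1=O | intermediate
16 | 6-[(5,7-dihydroxy-2,2-dimethyl-8-propanoyl-2H-chromen-6-yl)methyl]-3,5-dihydroxy-4,4-dimethyl-2-propanoylcyclohexa-2,5-dien-1-one | CCC(=O)C1=C(O)C(C)(C)C(O)=C(Cc2c(O)c3c(c(C(=O)CC)c2O)OC(C)(C)C=C3)C1=O | target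

**Step count**

Total steps: 5. Longest linear sequence: 3 steps (1 → 4 → 10 → 16, or 11 → 13 → 14 → 16).

**Steps most likely to fail**

1. Step 5 (proposed new method). What may go wrong:
   - proton transfer from the acylated lactone to unreacted enolate stalls the acylation;
   - the enolate adds at the ketone or in conjugate fashion at C6 of the pyrandione instead of at its lactone carbonyl;
   - the aryl ethyl ketone is partly enolised;
   - phenoxide is eliminated from the lactone enolate.

   Fallback by known chemistry, setting out from 1 and 4 and returning at 16: flopropione 1 would be doubly C-methylated at one ring carbon (NaOMe, MeI, MeOH, 0 °C to rt; dearomatising alkylation) to 3,5-dihydroxy-4,4-dimethyl-2-propanoylcyclohexa-2,5-dien-1-one (2-propanoylfilicinic acid) F1. F1 would be aminomethylated at its free ring carbon with dimethylmethylideneammonium iodide (MeCN, rt) to the Mannich base 6-[(dimethylamino)methyl]-3,5-dihydroxy-4,4-dimethyl-2-propanoylcyclohexa-2,5-dien-1-one F2. F2 would be heated with chromene 4 in dioxane (90 °C); loss of dimethylamine and conjugate addition of C6 of 4 to the resulting acceptor should give 16 without the homodimers of a free-formaldehyde coupling. In this variant the carbocycle comes from the arene of 1 and is not closed.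

2. Step 2. What may go wrong: formaldehyde links two molecules of 4 through C6 before it is taken up by Meldrum's acid, or the alkylidene is consumed by a second molecule of 5. Fallback setting out from 4 and returning at 10: 4 would be aminomethylated at C6 with dimethylmethylideneammonium iodide (MeCN, rt) to 1-{6-[(dimethylamino)methyl]-5,7-dihydroxy-2,2-dimethyl-2H-chromen-8-yl}propan-1-one F3. F3 would be heated with 5 in toluene–pyridine (100 °C); thermal loss of dimethylamine, Michael addition of Meldrum's acid to the benzylic carbon, lactonisation with loss of acetone and decarboxylation should give 10. Free formaldehyde never meets the arene in this polarity-reversed variant.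

3. Step 1. What may go wrong: poor regioselectivity of the electrocyclisation (closure onto the oxygen para to the ketone) and a second annulation at C6. Fallback setting out from 1 and returning at 10, with the order of ring formation reversed so that the lactone blocks the wrong oxygen: 1 would be condensed with 5 and 6 (one equivalent each, pyridine, 100 °C) to 5,7-dihydroxy-6-propanoyl-3,4-dihydro-2H-chromen-2-one F4, the lactone closing on the unchelated hydroxyl para to the ketone. In F4 the only free ring carbon lies between the lactone oxygen and the hydroxyl ortho to the ketone, so annulation with 2 (ethylenediammonium diacetate, toluene–THF, 80 °C) can close the pyran only onto that hydroxyl and should give 10 directly, bypassing 4.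

**Further compounds**

F1 | step 5 | 3,5-dihydroxy-4,4-dimethyl-2-propanoylcyclohexa-2,5-dien-1-one (2-propanoylfilicinic acid) | CCC(=O)C1=C(O)C(C)(C)C(O)=CC1=O
F2 | step 5 | 6-[(dimethylamino)methyl]-3,5-dihydroxy-4,4-dimethyl-2-propanoylcyclohexa-2,5-dien-1-one | CCC(=O)C1=C(O)C(C)(C)C(O)=C(CN(C)C)C1=O
F3 | step 2 | 1-{6-[(dimethylamino)methyl]-5,7-dihydroxy-2,2-dimethyl-2H-chromen-8-yl}propan-1-one | CCC(=O)c1c(O)c(CN(C)C)c(O)c2C=CC(C)(C)Oc12
F4 | step 1 | 5,7-dihydroxy-6-propanoyl-3,4-dihydro-2H-chromen-2-one | CCC(=O)c1c(O)cc2OC(=O)CCc2c1O
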